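The runs were generated by integration with made-up constants; scatter was added.

The ratio that carries this flask is B, the Q ever made over the share of E missing from the balance.

| flask | E | X | remark | time |
|---|---|---|---|---|
| midnight | 0.060 M | 0.5 mol% | run made earlier |  |
| autumn | 0.13 M | 0.5 mol% | run made earlier |  |
| dusk | 0.089 M | 1 mol% | run made earlier |  |
| flask | 0.089 M | 0.5 mol% |  | 80 min |

| run | time / min | E / % | Q / % | J / % |
|---|---|---|---|---|
| midnight | 20.0 | 0.9 | 29.9 | 31.3 |
| midnight | 40.0 | 0 | 29.5 | 29.2 |
| midnight | 60.0 | 0.3 | 29.8 | 30.5 |
| midnight | 80.0 | 0 | 30.3 | 28.7 |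
| autumn | 6.00 | 0 | 32.8 | 44.2 |
| autumn | 15.0 | 0.3 | 35.1 | 41.8 |
| autumn | 30.0 | 1.5 | 32.9 | 42.1 |
| autumn | 80.0 | 0 | 33.4 | 42.2 |
| dusk | 20.0 | 1.6 | 47.2 | 31.9 |
| dusk | 40.0 | 0 | 45.4 | 32.5 |
| dusk | 60.0 | 1.3 | 46.7 | 32.3 |
| dusk | 80.0 | 0 | 46.2 | 32.9 |

(standard deviation of a reading: 1 percentage point)

* which holds at 80 min: what has brought the reaction to rest, or that it has not come to rest (forward and back rates have come level / it is still moving / no working catalyst is left / all of E has reacted)
* share of the E used up at 80 min
* Q at 80 min, in percent of the E charged
* J at 80 min, in percent of the E charged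

- a species is counted by the E in it: one J counts as two
- the numbers in the tables scatter by 1 percentage point (one standard deviation)
- the reaction counts as stopped when no species that holds the E changes by six tenths of a point or more over the second half of the time

In every earlier run E reads about zero from the first sampling and the yields stay flat within the scatter, so I expect the same of this flask at 80 min.

One thing looks contradictory. From midnight to autumn, at equal loading, the catalyst concentration [X], loading times charge, goes from 3.00 × 10⁻⁴ M to 6.50 × 10⁻⁴ M, twice as much, yet Q at 80 min moves only from 30.3% to 33.4%. It clears up if I read each J as a Q that has taken up one more E. The Q ever made is then Q + J/2, and the missing share is 100% minus Q minus J.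

So B is 1.09 at midnight and 2.23 in autumn, twice as much, and 3.00 at dusk. If both routes are first order in E, B follows [X]. The branch constant κ, B over [X], reads on average 3480 M⁻¹.

For this flask κ gives B = 1.55. The part of the Q made that J has taken reads 0.321 at midnight and 0.387 in autumn. The flask's charge lies between those two, so I take the midpoint, 0.354. The balance then gives me Q 32.3% and J 35.4%.

The forecast, reasoning that “Every earlier run ends with E at about zero and flat yields”, says: all of E has reacted, conversion 100%, Q 32%, J 37.5%. My J is lower than the forecast's.

The flask gives: all of E has reacted, conversion 100%, Q 31.5%, J 36.6%.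

    E + Q → J (k = 0.130 M⁻¹ s⁻¹)
    E + X → X + Q (k = 13.0 M⁻¹ s⁻¹)
    E → G (k = 0.00370 s⁻¹)

The missing share is G, 31.9%, so this flask's B is 1.56 against the 1.55 carried. The largest single effect on this flask's Q is the step from E + Q to J: struck out, Q reads 61.0% instead of 31.5%, a difference of 29 percentage points. In the neighbour flask with 1.2 mol% of X, κ gives B = 3.71, and the computed flask gives 3.75.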